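## Plan

- **Retrosynthesis:** the two ester C–O bonds are cut first and the side chains are taken back in oxidation level (enal CHO to the isopropenyl methyl, carbinol to acetyl). Then the C2–C3 bond of the dihydrofuran is cut, then the allylic C–B bond and the aryl O–CH2 bond, which leads to 5-acetylsalicylaldehyde, methallyl chloride and a pinacol borate.
- **Enabling feature:** C2 is an aryl-ether carbon carrying a 2-propenyl unit and C3 is a benzylic carbinol carbon, and the two are joined through O1–C7a–C3a of the benzene ring. This is the retron of a γ-aryloxyallylboration in which the arene tethers the enol ether to the aldehyde.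
- **Forward:** O-methallylation, acetal masking, deprotonation/borylation and unmasking give the (Z)-γ-aryloxyallylboronate aldehyde. The only ring to be built, the dihydrofuran, closes in step 5 by C2–C3 formation. The two esters and the enal follow.
- **Stereochemistry:** the 2,3-cis relation comes from the Z enol ether in a chair transition state and the absolute sense from a chiral phosphoric acid. The side-chain (S)-carbinol comes from Ru–TsDPEN transfer hydrogenation.

Key step: step 5

Remark: aldehyde 9 is assumed to close only slowly without acid at or below 0 °C, because pinacol (Z)-γ-alkoxyallylboronates are sluggish toward aldehydes; it is therefore isolated cold and used at once.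

## Route

Step 1
Reactants: 1 5-acetyl-2-hydroxybenzaldehyde; 2 3-chloro-2-methylprop-1-ene
Product: 3 5-acetyl-2-[(2-methylprop-2-en-1-yl)oxy]benzaldehyde
Conditions: K2CO3 (1.5 equiv), KI (10 mol%), DMF, 60 °C
Reagents that add atoms: 3-chloro-2-methylprop-1-ene 2, C=C(C)CCl
Why: Williamson ether synthesis: the phenoxide of 1 displaces chloride from the primary allylic halide by SN2 with iodide (Finkelstein) assistance, and K2CO3 touches neither carbonyl group.

Step 2
Reactants: 3 5-acetyl-2-[(2-methylprop-2-en-1-yl)oxy]benzaldehyde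
Product: 4 2-(dimethoxymethyl)-4-(1,1-dimethoxyethyl)-1-[(2-methylprop-2-en-1-yl)oxy]benzene
Conditions: HC(OMe)3 (4 equiv), MeOH, p-TsOH·H2O (2 mol%), rt; Et3N quench before concentration
Reagents that add atoms: trimethyl orthoformate, COC(OC)OC; methanol, CO
Why: Acid-catalysed acetalisation with the orthoformate as dehydrating methoxy donor turns both the aldehyde and the aryl ketone into dimethyl acetals, so that no electrophilic carbonyl and no enolisable CH remains for the organolithium step, while the methallyl ether is inert to catalytic acid at ambient temperature.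

Step 3
Reactants: 4 2-(dimethoxymethyl)-4-(1,1-dimethoxyethyl)-1-[(2-methylprop-2-en-1-yl)oxy]benzene; 5 2-isopropoxy-4,4,5,5-tetramethyl-1,3,2-dioxaborolane
Product: 8 2-[(2Z)-3-[2-(dimethoxymethyl)-4-(1,1-dimethoxyethyl)phenoxy]-2-methylprop-2-en-1-yl]-4,4,5,5-tetramethyl-1,3,2-dioxaborolane, via oxyallyllithium 6 (not isolated), via lithium allylborate 7 (not isolated)
Conditions: s-BuLi (1.15 equiv), THF, −78 °C; i-PrOBpin (1.3 equiv), −78 °C; AcOH (1.2 equiv), −78 °C to rt
Reagents that add atoms: 2-isopropoxy-4,4,5,5-tetramethyl-1,3,2-dioxaborolane 5, CC(C)OB1OC(C)(C)C(C)(C)O1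
Why: Allylic deprotonation α to oxygen followed by electrophilic borylation, the established entry to (Z)-γ-alkoxyallylboronates: s-BuLi removes an OCH2 proton to give the lithium-bridged oxyallyl anion 6 with oxygen and the CH2 terminus cis (the 2-methyl group disfavours the other form), the borate ester is taken up at the unhindered terminus as ate complex 7, and loss of isopropoxide on acidification leaves the Z enol ether, the acetals being inert to the base at −78 °C.

Step 4
Reactants: 8 2-[(2Z)-3-[2-(dimethoxymethyl)-4-(1,1-dimethoxyethyl)phenoxy]-2-methylprop-2-en-1-yl]-4,4,5,5-tetramethyl-1,3,2-dioxaborolane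
Product: 9 5-acetyl-2-{[(1Z)-2-methyl-3-(4,4,5,5-tetramethyl-1,3,2-dioxaborolan-2-yl)prop-1-en-1-yl]oxy}benzaldehyde
Conditions: pyridinium p-toluenesulfonate (10 mol%), acetone/H2O (10:1), 0 °C; aq NaHCO3; kept cold, used at once
Reagents that add atoms: water, O
Why: Acid-catalysed acetal hydrolysis: aryl-substituted dimethyl acetals ionise to oxocarbenium ions orders of magnitude faster than an aryl enol ether is protonated at carbon, and pinacol allylboronates tolerate buffered weak acid, so both carbonyl groups should be released while the Z-γ-aryloxyallylboronate and its geometry stay intact.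

Step 5
Reactants: 9 5-acetyl-2-{[(1Z)-2-methyl-3-(4,4,5,5-tetramethyl-1,3,2-dioxaborolan-2-yl)prop-1-en-1-yl]oxy}benzaldehyde
Product: 11 1-[(2R,3R)-3-hydroxy-2-(prop-1-en-2-yl)-2,3-dihydro-1-benzofuran-5-yl]ethanone, via pinacol borate 10 (not isolated)
Conditions: (S)-TRIP [(S)-3,3'-bis(2,4,6-triisopropylphenyl)-1,1'-binaphthalene-2,2'-diyl hydrogen phosphate] (10 mol%), toluene, −40 °C; then aq NaHCO3
Reagents that add atoms: none
Why: Proposed new method: the phosphoric acid hydrogen-bonds to a pinacolate oxygen of 9, boron binds the formyl oxygen, and the enol-ether carbon (γ to boron) adds to the formyl carbon through a six-membered chair with allylic transposition, which forms C2–C3, turns the CH2–B unit into the isopropenyl CH2 and gives borate 10, cleaved to 11 on aqueous work-up. The closest known reactions are the intramolecular γ-alkoxyallylboration of alkyl-tethered aldehydes to 2-alkenyl-3-hydroxy cyclic ethers and the phosphoric-acid-catalysed intermolecular allylboration of aryl aldehydes; the aryl-tethered five-membered closure has not been shown. The dihydrofuran ring closes 5-exo-trig with respect to the carbonyl group, the two arene carbons C7a and C3a serving as the tether. The relative configuration follows from the Z enol ether: the aryloxy oxygen must be axial and the formyl aryl group equatorial in the chair, the only arrangement the two-atom tether can span, so the isopropenyl group at C2 and the oxygen at C3 emerge cis. The absolute configuration is set by the acid: by analogy with the intermolecular reaction, in which the (R)-acid is understood to deliver the allyl unit to the Re face of aryl aldehydes, the (S)-acid should expose the Si face and give (2R,3R), a sense that would have to be confirmed on the first sample. The step needs aldehyde-over-ketone selectivity, secured by the much lower reactivity of the acetyl group toward allylboronates, and it needs the acid-bound pathway to outrun the acid-free closure, for which the sluggish pinacol ester and the low temperature are chosen.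

Step 6
Reactants: 11 1-[(2R,3R)-3-hydroxy-2-(prop-1-en-2-yl)-2,3-dihydro-1-benzofuran-5-yl]ethanone; 12 3-methylbutanoyl chloride
Product: 13 (2R,3R)-5-acetyl-2-(prop-1-en-2-yl)-2,3-dihydro-1-benzofuran-3-yl 3-methylbutanoate
Conditions: 3-methylbutanoyl chloride (1.3 equiv), pyridine, DMAP (5 mol%), CH2Cl2, 0 °C
Reagents that add atoms: 3-methylbutanoyl chloride 12, CC(C)CC(=O)Cl
Why: DMAP-catalysed O-acylation through the acylpyridinium ion; the C3–O bond is not broken, so both stereocenters are retained, and the basic medium avoids ionisation at C3 and loss of water to the benzofuran.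

Step 7
Reactants: 13 (2R,3R)-5-acetyl-2-(prop-1-en-2-yl)-2,3-dihydro-1-benzofuran-3-yl 3-methylbutanoate
Product: 14 (2R,3R)-5-[(1S)-1-hydroxyethyl]-2-(prop-1-en-2-yl)-2,3-dihydro-1-benzofuran-3-yl 3-methylbutanoate
Conditions: RuCl[(S,S)-TsDPEN](p-cymene) (2 mol%), HCO2H/Et3N (5:2), CH2Cl2, rt
Reagents that add atoms: none
Why: Noyori asymmetric transfer hydrogenation: the ruthenium hydride and the amine proton of the (S,S)-TsDPEN complex are delivered to the aryl methyl ketone in an outer-sphere six-membered transition state with the substrate arene under the p-cymene ligand, which should give the (S)-1-arylethanol under catalyst control, while the isolated alkene and the ester are not reduced and loss of CO2 makes the reduction irreversible.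

Step 8
Reactants: 14 (2R,3R)-5-[(1S)-1-hydroxyethyl]-2-(prop-1-en-2-yl)-2,3-dihydro-1-benzofuran-3-yl 3-methylbutanoate; 15 3-methylbut-2-enoic acid
Product: 16 (1S)-1-[(2R,3R)-3-[(3-methylbutanoyl)oxy]-2-(prop-1-en-2-yl)-2,3-dihydro-1-benzofuran-5-yl]ethyl 3-methylbut-2-enoate
Conditions: 3-methylbut-2-enoic acid (1.5 equiv), DCC (1.5 equiv), DMAP (10 mol%), CH2Cl2, 0 °C to rt
Reagents that add atoms: 3-methylbut-2-enoic acid 15, CC(C)=CC(=O)O
Why: Steglich esterification: the carbodiimide-activated acid is passed through the DMAP acylpyridinium ion to the carbinol oxygen, so the (S) centre is retained, and using the free acid instead of the acid chloride with an amine base avoids vinylketene formation and deconjugation of the senecioyl unit.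

Step 9
Reactants: 16 (1S)-1-[(2R,3R)-3-[(3-methylbutanoyl)oxy]-2-(prop-1-en-2-yl)-2,3-dihydro-1-benzofuran-5-yl]ethyl 3-methylbut-2-enoate
Product: 17 (1S)-1-[(2R,3R)-2-(3-hydroxyprop-1-en-2-yl)-3-[(3-methylbutanoyl)oxy]-2,3-dihydro-1-benzofuran-5-yl]ethyl 3-methylbut-2-enoate
Conditions: SeO2 (0.5 equiv), t-BuOOH (3 equiv), CH2Cl2, rt
Reagents that add atoms: selenium dioxide, O=[Se]=O; tert-butyl hydroperoxide, CC(C)(C)OO
Why: Riley allylic oxidation in its catalytic form: ene reaction of SeO2 with the electron-rich 1,1-disubstituted alkene and [2,3]-sigmatropic shift should hydroxylate the isopropenyl methyl group in preference to the tertiary oxygen-bearing C2–H and to the electron-poor senecioate alkene, leaving C2 untouched; any aldehyde formed alongside is carried forward.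

Step 10
Reactants: 17 (1S)-1-[(2R,3R)-2-(3-hydroxyprop-1-en-2-yl)-3-[(3-methylbutanoyl)oxy]-2,3-dihydro-1-benzofuran-5-yl]ethyl 3-methylbut-2-enoate
Product: 18 (1S)-1-[(2R,3R)-3-[(3-methylbutanoyl)oxy]-2-(3-oxoprop-1-en-2-yl)-2,3-dihydro-1-benzofuran-5-yl]ethyl 3-methylbut-2-enoate
Conditions: MnO2 (activated, 15 equiv), CH2Cl2, rt
Reagents that add atoms: none
Why: MnO2 oxidation, selective for allylic alcohols, should convert the primary allylic alcohol into the 2-substituted acrolein under neutral conditions that leave both benzylic esters and all three stereocenters untouched.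

## Compound list

1 | 5-acetyl-2-hydroxybenzaldehyde (5-acetylsalicylaldehyde) | CC(=O)c1ccc(O)c(C=O)c1 | starting material
2 | 3-chloro-2-methylprop-1-ene (methallyl chloride) | C=C(C)CCl | starting material
3 | 5-acetyl-2-[(2-methylprop-2-en-1-yl)oxy]benzaldehyde | CC(=O)c1ccc(OCC(C)=C)c(C=O)c1 | intermediate
4 | 2-(dimethoxymethyl)-4-(1,1-dimethoxyethyl)-1-[(2-methylprop-2-en-1-yl)oxy]benzene | COC(OC)c1cc(C(C)(OC)OC)ccc1OCC(C)=C | intermediate
5 | 2-isopropoxy-4,4,5,5-tetramethyl-1,3,2-dioxaborolane | CC(C)OB1OC(C)(C)C(C)(C)O1 | starting material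
6 | {1-[2-(dimethoxymethyl)-4-(1,1-dimethoxyethyl)phenoxy]-2-methylprop-2-en-1-yl}lithium (oxyallyllithium) | [Li]C(Oc1ccc(C(C)(OC)OC)cc1C(OC)OC)C(C)=C | intermediate
7 | lithium [(2Z)-3-[2-(dimethoxymethyl)-4-(1,1-dimethoxyethyl)phenoxy]-2-methylprop-2-en-1-yl](isopropoxy)(pinacolato)borate | [Li+].COC(OC)c1cc(C(C)(OC)OC)ccc1O/C=C(/C)C[B-]1(OC(C)C)OC(C)(C)C(C)(C)O1 | intermediate
8 | 2-[(2Z)-3-[2-(dimethoxymethyl)-4-(1,1-dimethoxyethyl)phenoxy]-2-methylprop-2-en-1-yl]-4,4,5,5-tetramethyl-1,3,2-dioxaborolane | COC(OC)c1cc(C(C)(OC)OC)ccc1O/C=C(/C)CB1OC(C)(C)C(C)(C)O1 | intermediate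
9 | 5-acetyl-2-{[(1Z)-2-methyl-3-(4,4,5,5-tetramethyl-1,3,2-dioxaborolan-2-yl)prop-1-en-1-yl]oxy}benzaldehyde | CC(=O)c1ccc(O/C=C(/C)CB2OC(C)(C)C(C)(C)O2)c(C=O)c1 | intermediate
10 | 1-[(2R,3R)-2-(prop-1-en-2-yl)-3-[(4,4,5,5-tetramethyl-1,3,2-dioxaborolan-2-yl)oxy]-2,3-dihydro-1-benzofuran-5-yl]ethanone | C=C(C)[C@H]1Oc2ccc(C(C)=O)cc2[C@H]1OB3OC(C)(C)C(C)(C)O3 | intermediate
11 | 1-[(2R,3R)-3-hydroxy-2-(prop-1-en-2-yl)-2,3-dihydro-1-benzofuran-5-yl]ethanone | C=C(C)[C@H]1Oc2ccc(C(C)=O)cc2[C@H]1O | intermediate
12 | 3-methylbutanoyl chloride (isovaleryl chloride) | CC(C)CC(=O)Cl | starting material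
13 | (2R,3R)-5-acetyl-2-(prop-1-en-2-yl)-2,3-dihydro-1-benzofuran-3-yl 3-methylbutanoate | C=C(C)[C@H]1Oc2ccc(C(C)=O)cc2[C@H]1OC(=O)CC(C)C | intermediate
14 | (2R,3R)-5-[(1S)-1-hydroxyethyl]-2-(prop-1-en-2-yl)-2,3-dihydro-1-benzofuran-3-yl 3-methylbutanoate | C=C(C)[C@H]1Oc2ccc([C@H](C)O)cc2[C@H]1OC(=O)CC(C)C | intermediate
15 | 3-methylbut-2-enoic acid (senecioic acid) | CC(C)=CC(=O)O | starting material
16 | (1S)-1-[(2R,3R)-3-[(3-methylbutanoyl)oxy]-2-(prop-1-en-2-yl)-2,3-dihydro-1-benzofuran-5-yl]ethyl 3-methylbut-2-enoate | C=C(C)[C@H]1Oc2ccc([C@H](C)OC(=O)C=C(C)C)cc2[C@H]1OC(=O)CC(C)C | intermediate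
17 | (1S)-1-[(2R,3R)-2-(3-hydroxyprop-1-en-2-yl)-3-[(3-methylbutanoyl)oxy]-2,3-dihydro-1-benzofuran-5-yl]ethyl 3-methylbut-2-enoate | C=C(CO)[C@H]1Oc2ccc([C@H](C)OC(=O)C=C(C)C)cc2[C@H]1OC(=O)CC(C)C | intermediate
18 | (1S)-1-[(2R,3R)-3-[(3-methylbutanoyl)oxy]-2-(3-oxoprop-1-en-2-yl)-2,3-dihydro-1-benzofuran-5-yl]ethyl 3-methylbut-2-enoate | C=C(C=O)[C@H]1Oc2ccc([C@H](C)OC(=O)C=C(C)C)cc2[C@H]1OC(=O)CC(C)C | target

## Step count and risks

Total step count: 10. Longest linear sequence: 10 steps, from 1 to 18.

Steps most likely to fail: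

**Step 5 (loss of catalyst control).** The acid-free closure may outrun the acid-bound pathway, possibly already during the unmasking in step 4, or the hindered acid may fail to engage the tethered boronate; the cis alcohol would then form with little or no enantiomeric excess. The fallback gives up catalytic control and resolves. Aldehyde 9 would be left in toluene at ambient temperature without acid, the substrate-controlled mode of intramolecular alkoxyallylboration, to give the racemic pinacol borate F1, which aqueous work-up cleaves to the racemic cis alcohol F2. Kinetic resolution with immobilised Candida antarctica lipase B and vinyl acetate in MTBE at 30 °C should, on the usual size rule for lipases with the fused arene as the large group, acetylate the (2S,3S) antipode to the (2S,3S)-acetate F3 and leave the (2R,3R)-alcohol, which is compound 11, where the route is rejoined.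

**Step 3 (wrong site of metalation).** Metalation at the ring or beside the acetal oxygens, or base-induced loss of methanol from the ketal, may compete with deprotonation at the OCH2 group. The fallback changes the latent carbonyls from acetals to alkoxides and returns them by oxidation instead of acid, setting out from 3. NaBH4 in MeOH at 0 °C should reduce both carbonyl groups to the diol 1-{3-(hydroxymethyl)-4-[(2-methylprop-2-en-1-yl)oxy]phenyl}ethan-1-ol F4, racemic at a centre that is later re-oxidised. n-BuLi (2 equiv) and then s-BuLi (1.2 equiv) in THF at −78 °C should give the dialkoxide oxyallyllithium F5. Borate 5 would be taken up as the lithium allylborate F6, and AcOH would release the (Z)-boronate diol F7. Dess–Martin periodinane (1,1,1-triacetoxy-1,1-dihydro-1,2-benziodoxol-3(1H)-one) with pyridine in CH2Cl2 at 0 °C would then oxidise both benzylic alcohols to keto aldehyde 9, where the route is rejoined. Steps 2 to 4 are bypassed, so no acid meets the enol ether.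

**Step 9 (poor site selectivity or over-oxidation).** The selenium reagent may attack the senecioate methyl groups or the ring C2–H, or conversion may stall. The fallback brings the oxygen in through chlorine, setting out from 16. Ene-type chlorination with hypochlorous acid generated from Ca(OCl)2 and CO2 in CH2Cl2/H2O at 0 °C, which is selective for the electron-rich 1,1-disubstituted alkene, should give the allylic chloride (1S)-1-[(2R,3R)-2-(3-chloroprop-1-en-2-yl)-3-[(3-methylbutanoyl)oxy]-2,3-dihydro-1-benzofuran-5-yl]ethyl 3-methylbut-2-enoate F8. N-methylmorpholine N-oxide with catalytic NaI in MeCN at rt (Ganem-type N-oxide oxidation) would convert it directly into the enal 18, so that steps 9 and 10 are both replaced.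

## Further compounds

F1 | step 5 | racemic 1-[(2R*,3R*)-2-(prop-1-en-2-yl)-3-[(4,4,5,5-tetramethyl-1,3,2-dioxaborolan-2-yl)oxy]-2,3-dihydro-1-benzofuran-5-yl]ethanone | C=C(C)[C@H]1Oc2ccc(C(C)=O)cc2[C@H]1OB3OC(C)(C)C(C)(C)O3.C=C(C)[C@@H]1Oc2ccc(C(C)=O)cc2[C@@H]1OB3OC(C)(C)C(C)(C)O3
F2 | step 5 | racemic 1-[(2R*,3R*)-3-hydroxy-2-(prop-1-en-2-yl)-2,3-dihydro-1-benzofuran-5-yl]ethanone | C=C(C)[C@H]1Oc2ccc(C(C)=O)cc2[C@H]1O.C=C(C)[C@@H]1Oc2ccc(C(C)=O)cc2[C@@H]1O
F3 | step 5 | (2S,3S)-5-acetyl-2-(prop-1-en-2-yl)-2,3-dihydro-1-benzofuran-3-yl acetate | C=C(C)[C@@H]1Oc2ccc(C(C)=O)cc2[C@@H]1OC(C)=O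
F4 | step 3 | 1-{3-(hydroxymethyl)-4-[(2-methylprop-2-en-1-yl)oxy]phenyl}ethan-1-ol (racemic) | CC(O)c1ccc(OCC(C)=C)c(CO)c1
F5 | step 3 | trilithium species: dilithium dialkoxide of F4 lithiated at the OCH2 carbon | [Li]OC(C)c1ccc(OC([Li])C(C)=C)c(CO[Li])c1
F6 | step 3 | lithium (isopropoxy)(pinacolato)[(2Z)-3-aryloxy-2-methylprop-2-en-1-yl]borate of the dilithium dialkoxide | [Li+].[Li]OC(C)c1ccc(O/C=C(/C)C[B-]2(OC(C)C)OC(C)(C)C(C)(C)O2)c(CO[Li])c1
F7 | step 3 | 1-{3-(hydroxymethyl)-4-{[(1Z)-2-methyl-3-(4,4,5,5-tetramethyl-1,3,2-dioxaborolan-2-yl)prop-1-en-1-yl]oxy}phenyl}ethan-1-ol | CC(O)c1ccc(O/C=C(/C)CB2OC(C)(C)C(C)(C)O2)c(CO)c1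
F8 | step 9 | (1S)-1-[(2R,3R)-2-(3-chloroprop-1-en-2-yl)-3-[(3-methylbutanoyl)oxy]-2,3-dihydro-1-benzofuran-5-yl]ethyl 3-methylbut-2-enoate | C=C(CCl)[C@H]1Oc2ccc([C@H](C)OC(=O)C=C(C)C)cc2[C@H]1OC(=O)CC(C)C
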